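Percent of the starting material charged is my unit, so I first ask how many percent of it can reach target at all.

the same everywhere: free enzyme 10 µM

|  | starting material | protic impurity | temperature | remark | time |
|---|---|---|---|---|---|
| violet | 0.15 M | 0.010 M | 45 °C | run made earlier |  |
| south-west | 0.10 M | 0.0100 M | 45 °C |  | 10 h |
| south-east | 0.10 M | 0.0100 M | 30 °C |  | 10 h |
| south | 0.10 M | 0.0100 M | 0 °C |  | 10 h |
| north-west | 0.10 M | 0.0100 M | 15 °C |  | 10 h |

violet run (percent of the starting material charged)

| time / min | target / % | starting material / % |
|---|---|---|
| 5.00 | 8.0 | 67.5 |
| 8.00 | 11.4 | 55.5 |
| 12.0 | 15.4 | 42.3 |
| 20.0 | 20.0 | 25.2 |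
| 40.0 | 23.8 | 7.2 |
| 60.0 | 24.1 | 2.6 |

(each reading ± 0.3 percentage points)

- the numbers in the tables scatter with a standard deviation of 0.3 percentage points
- the earlier runs do not show what temperature does; that part of a forecast is a guess

* the flask with the highest amount of target, in percent of the starting material charged ("all alike" if they lie within 1.5 percentage points) (south-west / south-east / south / north-west / all alike)
* final target, as a percentage of the starting material charged, in south-west
* final target, as a percentage of the starting material charged, in south-east
* final target, as a percentage of the starting material charged, in south
* final target, as a percentage of the starting material charged, in north-west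

I assume that the protic impurity destroys starting material quickly and one for one, and I treat that side step as finished, with the impurity as its limiting reagent. What it leaves is the free pool, the charge minus the impurity, as a share of the charge: 90.0% in each of the four flasks, and 93.3% in the violet run.

Turned round, the question is whether the impurity could explain the low yield of the violet run. At its last reading, 73.3% of the charge is neither target nor starting material. For the impurity to account for that, its charge would have to be 0.110 M, but it is 0.010 M, so a second loss is at work in the violet run.

Of the pool used by that reading, target holds 26.6%, which is my reading of the selectivity. If that share also holds at the lower charge of south-west, which stands at the temperature of the violet run, it gives south-west 23.9%. The runs give no share for the colder flasks, so for them my reckoning stops at the ceiling 90.0%.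

The forecast names north-west, with 25% in south-west, 27% in south-east, 19% in south and 28% in north-west. Its ground for cooling is: “I tentatively assume the catalysed route has the lower barrier, so cooling modestly improves selectivity.”

The flasks give north-west as the best, with 23.8% in south-west, 46.5% in south-east, 62.0% in south and 66.3% in north-west.

    starting material + free enzyme → target + free enzyme, rate k1*[starting material]^2*[free enzyme]/(1 + ([starting material]/Kh1)^2) (0.0560 M, k = 57000 M⁻² min⁻¹, Ea = 36.0 kJ mol⁻¹)
    starting material + protic impurity → quenched substrate (k = 1.50 M⁻¹ min⁻¹, Ea = 42.0 kJ mol⁻¹)
    free enzyme → unfolded enzyme (k = 9.60 × 10⁻⁵ min⁻¹, Ea = 240 kJ mol⁻¹)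
    2 free enzyme ⇌ resting dimer (K = 39000 M⁻¹, k = 2700 M⁻¹ min⁻¹, Ea = 42.0 kJ mol⁻¹, ΔH = −4.00 kJ mol⁻¹)
    starting material → uncatalysed product (k = 0.00750 min⁻¹, Ea = 97.0 kJ mol⁻¹)
    (constants at 30 °C)

In north-west, starting material, target and uncatalysed product add up to 90.0%, the free pool, and quenched substrate holds 10.0%. There the catalysed route uses starting material 6.4 times as fast as the uncatalysed route at the start and 4.8 times as fast at 1.51 h, and target holds 80.3% of the pool used.

In the neighbour like north-west but kept at 40 °C, starting material ends at 0%, so the pool 90.0% less the target 30.8% leaves 59.2% for uncatalysed product. The computed flask holds 59.2%.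

(The runs are simulated for substances that don't exist.)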